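**Retrosynthetic overview**

1. Locants used throughout, for the bicycle and for the arene it comes from: C-1 and C-4 are the bridgeheads, C-2 and C-3 the two carbonyl carbons, C-5 (bearing the propenoate chain)=C-6 the alkene, C-7 carries the aryl group and C-8 the carboxyl.
2. Enabling feature: ring C-1 to C-6 with its 2,3-dione is a ferulate ring at the o-quinone oxidation level (a Diels–Alder retron), and the C-8 carboxyl lies cis and γ to the C-3 ketone. Acid and ketone can therefore be tied as a methoxy γ-lactone acylal (the methyl pseudo-ester of a γ-keto acid), so the dienophile acid is its own traceless tether and C-3 a temporary stereocentre.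
3. Last disconnection: acid hydrolysis of that pseudo-ester, two catechol ketals and a tert-butyl ester. Key disconnection: bonds C-4–C-8 and C-1–C-7, made by dearomatising acyloxylation of a ferulate phenol at C-3 with a protected caffeic acid, then intramolecular Diels–Alder reaction.
4. The ferulate phenol comes from ferulic acid and an (S)-aryl-lactate by Mitsunobu inversion; the lactate (glycidate opening) and the protected caffeic acid (Heck reaction) both come from one aryl bromide.
5. Ring order: the arene rings are bought; the benzodioxole protecting rings are made first; the key step then closes the temporary lactone, ring C-1/C-2/C-3/C-4/C-8/C-7 and ring C-1/C-6/C-5/C-4/C-8/C-7 together, so the bicycle is completed last.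

Key step: step 8

Remark: the chiral aryl iodide of step 7 is taken as a purchasable reagent, and the target is drawn as the open 2,3-diketone although in wet solvents it may sit partly as a hydrate or ring-closed hydroxy-lactone form of the same compound.

**Route**

Step 1
Reactants: 1 4-bromobenzene-1,2-diol
Product: 2 5-bromo-2,2-diphenyl-1,3-benzodioxole
Conditions: Ph2CCl2 (1.2 equiv), neat, 170 °C
Reagents that add atoms: dichlorodiphenylmethane, ClC(Cl)(c1ccccc1)c1ccccc1
Why: Double substitution of the gem-dichloride by the two catechol oxygens (through a diaryl-stabilised cation) should give the five-membered diphenylmethylene ketal, a catechol protection that is stable to base, organometallics and oxidants and falls in aqueous acid; no stereocentre is formed.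

Step 2
Reactants: 2 5-bromo-2,2-diphenyl-1,3-benzodioxole; 3 acrylic acid
Product: 4 (2E)-3-(2,2-diphenyl-1,3-benzodioxol-5-yl)prop-2-enoic acid
Conditions: Pd(OAc)2 (2 mol %), P(o-tol)3, Et3N, DMF, 100 °C; then aq. HCl
Reagents that add atoms: none
Why: Mizoroki–Heck reaction, in which oxidative addition of the aryl bromide to zerovalent palladium, syn insertion of the acrylate with aryl at the β-carbon and syn β-hydride elimination should give the E-cinnamic acid.

Step 3
Reactants: 2 5-bromo-2,2-diphenyl-1,3-benzodioxole; 5 methyl (2S)-oxirane-2-carboxylate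
Product: 7 methyl (2S)-3-(2,2-diphenyl-1,3-benzodioxol-5-yl)-2-hydroxypropanoate, via arylmagnesium bromide 6 (not isolated)
Conditions: Mg, THF, 45 °C; then CuI (10 mol %), 5, THF, −30 → −10 °C; 1 M HCl, 0 °C
Reagents that add atoms: none
Why: Grignard formation followed by copper-catalysed SN2 opening of the glycidic ester at its unsubstituted C-3, which at low temperature should outrun addition to the ester; the C-2–O bond is not touched, so the (S) centre is carried over from the purchased epoxide.

Step 4
Reactants: 7 methyl (2S)-3-(2,2-diphenyl-1,3-benzodioxol-5-yl)-2-hydroxypropanoate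
Product: 8 (2S)-3-(2,2-diphenyl-1,3-benzodioxol-5-yl)-2-hydroxypropanoic acid
Conditions: LiOH·H2O, THF/H2O (3:1), 0 °C; then 1 M HCl to pH 3
Reagents that add atoms: lithium hydroxide, [Li+].[OH-]
Why: Saponification of the methyl ester by acyl–oxygen cleavage; the α-hydroxy carboxylate is not enolised under these conditions and the ketal is stable to base.

Step 5
Reactants: 8 (2S)-3-(2,2-diphenyl-1,3-benzodioxol-5-yl)-2-hydroxypropanoic acid
Product: 9 tert-butyl (2S)-3-(2,2-diphenyl-1,3-benzodioxol-5-yl)-2-hydroxypropanoate
Conditions: Cl3CC(=NH)OtBu (2.5 equiv), CH2Cl2/cyclohexane, rt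
Reagents that add atoms: tert-butyl 2,2,2-trichloroacetimidate, CC(C)(C)OC(=N)C(Cl)(Cl)Cl
Why: The carboxylic acid protonates the imidate and the carboxylate captures the tert-butyl cation, whereas without an added Lewis acid the secondary alcohol should stay free; the stereocentre is not involved.

Step 6
Reactants: 9 tert-butyl (2S)-3-(2,2-diphenyl-1,3-benzodioxol-5-yl)-2-hydroxypropanoate; 10 (E)-ferulic acid
Product: 11 tert-butyl (2R)-3-(2,2-diphenyl-1,3-benzodioxol-5-yl)-2-{[(2E)-3-(4-hydroxy-3-methoxyphenyl)prop-2-enoyl]oxy}propanoate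
Conditions: PPh3, DIAD, THF, 0 °C → rt
Reagents that add atoms: none
Why: Mitsunobu esterification, in which the alcohol is activated as its alkoxyphosphonium ion and displaced by the carboxylate, the only pronucleophile acidic enough to be ionised by the betaine (the phenol is far less acidic); SN2 inversion at the activated α-carbon of the ester turns (S) into the (R) lactate centre of the target.

Step 7
Reactants: 12 (2R,2′R)-2,2′-[(2-iodo-1,3-phenylene)bis(oxy)]bis[N-(2,4,6-trimethylphenyl)propanamide]
Product: 13 (2R,2′R)-2,2′-{[2-(diacetoxyiodo)-1,3-phenylene]bis(oxy)}bis[N-(2,4,6-trimethylphenyl)propanamide]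
Conditions: AcOOH (ca. 35 % in AcOH), AcOH, 30 °C
Reagents that add atoms: peracetic acid, CC(=O)OO; acetic acid, CC(=O)O
Why: Standard oxidation of an aryl iodide to its diacetoxyiodoarene (trivalent iodine) by peracetic acid; the lactamide stereocentres are not involved.

Step 8
Reactants: 11 tert-butyl (2R)-3-(2,2-diphenyl-1,3-benzodioxol-5-yl)-2-{[(2E)-3-(4-hydroxy-3-methoxyphenyl)prop-2-enoyl]oxy}propanoate; 4 (2E)-3-(2,2-diphenyl-1,3-benzodioxol-5-yl)prop-2-enoic acid; 13 chiral diacetoxyiodoarene
Product: 16 methoxy-lactone cycloadduct (1R,3R,4R,7S,8R), via iodane bis-cinnamate 14 (not isolated), via dienone acylal 15 (not isolated)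
Conditions: 13 (1.2 equiv), 4 (2.5 equiv), PhCl, 40 °C, 15 mbar (−AcOH); then 11, CH2Cl2, −40 → 0 °C; then PhMe (0.005 M), 70 °C
Reagents that add atoms: none
Why: Proposed new method: the acetates of 13 are exchanged for acid 4 to give 14, phenol 11 binds to trivalent iodine through O-2 and one cinnamate is delivered to the methoxy-bearing ortho carbon C-3 with loss of aryl iodide 12, which is a Wessely-type acyloxylation of a guaiacol; the closest known reactions are that acyloxylation in racemic form with PhI(O2CR)2 or Pb(O2CR)4 and the enantioselective intramolecular oxidative spirolactonisation of phenols by the same lactamide-based chiral iodoarenes, and the new element is face-selective transfer of an external carboxylate, reasoned to work because that carboxylate is held on iodine inside the hydrogen-bonded chiral pocket when the C–O bond forms. Acylal 15 then reacts as in the known intramolecular Diels–Alder reaction of 6-acyloxycyclohexa-2,4-dienones: the diene C-1=C-6–C-5=C-4 and the tethered E-cinnamate combine in one suprafacial [4+2] event that forms C-4–C-8 and C-1–C-7 and so closes at once the temporary γ-lactone (O–C(=O)–C-8–C-4–C-3), the ring C-1–C-2–C-3–C-4–C-8–C-7 and the cyclohexene ring C-1–C-6–C-5–C-4–C-8–C-7. The O–C(=O) tether can reach only the diene terminus next to C-3, so CH–CO bonds to C-4 and CH–Ar to C-1 (also the electronically matched sense for an aryl-polarised alkene adding to a dienone), and the lactone forces the carboxyl carbon on C-8 syn to the C-2/C-3 bridge. The E geometry of the dienophile is conserved, which places the aryl group on C-7 trans to the carboxyl and syn to the C-5=C-6 bridge. The dienophile can add only to the diene face that bears the acyloxy group, so C-1, C-4, C-7 and C-8 are all relayed from the acylal centre C-3 set by the chiral iodane; (3R) is required, the (R,R) reagent is drawn, its face preference on this substrate has to be confirmed on a model, and the antipodal reagent is taken if the sense is opposite. The step needs oxidation of the single free phenol only, attack at C-3 over the para carbon C-5, and cycloaddition ahead of dienone dimerisation or acylal ionisation, which should be secured by the capped catechols, by the methoxy group together with the electron-poor C-5 substituent, and by intramolecularity at high dilution.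

Step 9
Reactants: 16 methoxy-lactone cycloadduct (1R,3R,4R,7S,8R)
Product: 17 Yunnaneic acid C
Conditions: TFA/H2O (9:1), 0 °C → rt
Reagents that add atoms: water, O
Why: Aqueous trifluoroacetic acid should cleave the tert-butyl ester (loss of isobutene), both diphenylmethylene ketals (to benzophenone) and the methoxy acylal, which as the pseudo-ester of a γ-keto acid opens far more readily than the side-chain ester to the C-3 ketone, the C-8 acid and methanol; no stereocentre is touched, since the bridgeheads cannot enolise and C-8 is α only to a carboxylic acid.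

**Compound list**

1 | 4-bromobenzene-1,2-diol (4-bromocatechol) | Oc1ccc(Br)cc1O | starting material
2 | 5-bromo-2,2-diphenyl-1,3-benzodioxole | Brc1ccc2OC(c3ccccc3)(c3ccccc3)Oc2c1 | intermediate
3 | acrylic acid (prop-2-enoic acid) | C=CC(=O)O | starting material
4 | (2E)-3-(2,2-diphenyl-1,3-benzodioxol-5-yl)prop-2-enoic acid (ketal-protected caffeic acid) | OC(=O)/C=C/c1ccc2OC(c3ccccc3)(c3ccccc3)Oc2c1 | intermediate
5 | methyl (2S)-oxirane-2-carboxylate (methyl (S)-glycidate) | COC(=O)[C@@H]1CO1 | starting material
6 | (2,2-diphenyl-1,3-benzodioxol-5-yl)magnesium bromide | Br[Mg]c1ccc2OC(c3ccccc3)(c3ccccc3)Oc2c1 | intermediate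
7 | methyl (2S)-3-(2,2-diphenyl-1,3-benzodioxol-5-yl)-2-hydroxypropanoate | COC(=O)[C@@H](O)Cc1ccc2OC(c3ccccc3)(c3ccccc3)Oc2c1 | intermediate
8 | (2S)-3-(2,2-diphenyl-1,3-benzodioxol-5-yl)-2-hydroxypropanoic acid | OC(=O)[C@@H](O)Cc1ccc2OC(c3ccccc3)(c3ccccc3)Oc2c1 | intermediate
9 | tert-butyl (2S)-3-(2,2-diphenyl-1,3-benzodioxol-5-yl)-2-hydroxypropanoate | CC(C)(C)OC(=O)[C@@H](O)Cc1ccc2OC(c3ccccc3)(c3ccccc3)Oc2c1 | intermediate
10 | (E)-ferulic acid, (2E)-3-(4-hydroxy-3-methoxyphenyl)prop-2-enoic acid | COc1cc(/C=C/C(=O)O)ccc1O | starting material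
11 | tert-butyl (2R)-3-(2,2-diphenyl-1,3-benzodioxol-5-yl)-2-{[(2E)-3-(4-hydroxy-3-methoxyphenyl)prop-2-enoyl]oxy}propanoate | COc1cc(/C=C/C(=O)O[C@H](Cc2ccc3OC(c4ccccc4)(c4ccccc4)Oc3c2)C(=O)OC(C)(C)C)ccc1O | intermediate
12 | (2R,2′R)-2,2′-[(2-iodo-1,3-phenylene)bis(oxy)]bis[N-(2,4,6-trimethylphenyl)propanamide] | C[C@@H](Oc1cccc(O[C@H](C)C(=O)Nc2c(C)cc(C)cc2C)c1I)C(=O)Nc1c(C)cc(C)cc1C | starting material
13 | (2R,2′R)-2,2′-{[2-(diacetoxyiodo)-1,3-phenylene]bis(oxy)}bis[N-(2,4,6-trimethylphenyl)propanamide] | C[C@@H](Oc1cccc(O[C@H](C)C(=O)Nc2c(C)cc(C)cc2C)c1I(OC(C)=O)OC(C)=O)C(=O)Nc1c(C)cc(C)cc1C | intermediate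
14 | iodane bis-cinnamate: the analogue of 13 in which both acetates are replaced by the carboxylate of 4 | C[C@@H](Oc1cccc(O[C@H](C)C(=O)Nc2c(C)cc(C)cc2C)c1I(OC(=O)/C=C/c1ccc2OC(c3ccccc3)(c3ccccc3)Oc2c1)OC(=O)/C=C/c1ccc2OC(c3ccccc3)(c3ccccc3)Oc2c1)C(=O)Nc1c(C)cc(C)cc1C | intermediate
15 | dienone acylal: tert-butyl (2R)-3-(2,2-diphenyl-1,3-benzodioxol-5-yl)-2-{[(2E)-3-[(3R)-3-methoxy-4-oxo-3-{[(2E)-3-(2,2-diphenyl-1,3-benzodioxol-5-yl)prop-2-enoyl]oxy}cyclohexa-1,5-dien-1-yl]prop-2-enoyl]oxy}propanoate | O=C1C=CC(/C=C/C(=O)O[C@H](Cc2ccc3OC(c4ccccc4)(c4ccccc4)Oc3c2)C(=O)OC(C)(C)C)=C[C@@]1(OC)OC(=O)/C=C/c1ccc2OC(c3ccccc3)(c3ccccc3)Oc2c1 | intermediate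
16 | methoxy-lactone cycloadduct (1R,3R,4R,7S,8R): bicyclo[2.2.2]oct-5-en-2-one in which C-3 carries OMe and the lactone oxygen, C-8 the lactone carbonyl (syn to C-3), C-7 the 2,2-diphenyl-1,3-benzodioxol-5-yl group (trans to the C-8 carbonyl, syn to C-5=C-6) and C-5 the (E)-propenoate of tert-butyl (2R)-3-(2,2-diphenyl-1,3-benzodioxol-5-yl)-2-hydroxypropanoate | O=C(/C=C/C1=C[C@H]2C(=O)[C@]3(OC)OC(=O)[C@@H]([C@H]13)[C@H]2c1ccc2OC(c3ccccc3)(c3ccccc3)Oc2c1)O[C@H](Cc1ccc2OC(c3ccccc3)(c3ccccc3)Oc2c1)C(=O)OC(C)(C)C | intermediate
17 | Yunnaneic acid C: (2R)-2-{[(2E)-3-[(1R,4R,7S,8R)-8-carboxy-7-(3,4-dihydroxyphenyl)-2,3-dioxobicyclo[2.2.2]oct-5-en-5-yl]prop-2-enoyl]oxy}-3-(3,4-dihydroxyphenyl)propanoic acid (locants as in the overview; CO2H syn to the diketone bridge, aryl syn to the alkene bridge) | O=C(/C=C/C1=C[C@H]2C(=O)C(=O)[C@@H]1[C@H](C(=O)O)[C@H]2c1ccc(O)c(O)c1)O[C@H](Cc1ccc(O)c(O)c1)C(=O)O | target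

**Step count and risks**

Total steps: 9. Longest linear sequence: 7 steps (1, 3, 4, 5, 6, 8, 9).

Steps most likely to fail:

1. Step 8 (bears the label Proposed new method). What may go wrong is poor facial selectivity in the transfer of the external carboxylate to C-3, competing attack at the para carbon C-5, or erosion of the acylal configuration by ionisation before the cycloaddition. Fallback with known chemistry, setting out from 11 (with 4) and coming back at 16: the classical modified Wessely oxidation is used instead, with Pb(OAc)4 added to 11 and an excess of 4 in CH2Cl2 at 0 °C, followed by heating in toluene at 80 °C. Without control at C-3 this should give 15 together with its C-3 epimer, the (3S)-dienone acylal F1. Each cyclises under the same tether control, to 16 and to the diastereomer with the mirror-image core, the (1S,3S,4S,7R,8S)-lactone cycloadduct F2. Because the (R)-lactate centre is already in place, these two adducts are diastereomers and are separated by chromatography; the route is rejoined at 16.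

2. Step 9. What may go wrong is incomplete opening of the pseudo-ester at an acidity that the diketone and the side-chain ester tolerate, or alkylation of the freed catechols by tert-butyl cations. Fallback, setting out from 16 and coming back at 17: the two events are separated. The activated lactone is first opened by acyl–oxygen attack with Me3SnOH (ClCH2CH2Cl, 60 °C; then dilute HCl), the hemiketal losing methanol, which should give the protected diketo acid F3 while the ketals and both other esters stay on. Aqueous TFA then has only the protecting groups to remove and delivers 17.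

3. Step 6. What may go wrong is competing O-alkylation of the free phenol, elimination of the activated β-aryl alcohol to a cinnamate, or incomplete inversion. Fallback, setting out from 9 and coming back at 11: the alcohol is converted with Tf2O and 2,6-lutidine (CH2Cl2, −78 °C) into the (S)-triflate F4, which is displaced with inversion by cesium ferulate (from 10 and 0.5 equiv Cs2CO3, DMF, 0 °C), a carboxylate SN2 reaction of an α-triflyloxy ester in which only the carboxylate of ferulic acid is ionised.

**Further compounds**

F1 | step 8 | (3S)-dienone acylal, C-3 epimer of 15 | O=C1C=CC(/C=C/C(=O)O[C@H](Cc2ccc3OC(c4ccccc4)(c4ccccc4)Oc3c2)C(=O)OC(C)(C)C)=C[C@]1(OC)OC(=O)/C=C/c1ccc2OC(c3ccccc3)(c3ccccc3)Oc2c1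
F2 | step 8 | (1S,3S,4S,7R,8S)-lactone cycloadduct, diastereomer of 16 with the mirror-image core and the same (R)-lactate | O=C(/C=C/C1=C[C@@H]2C(=O)[C@@]3(OC)OC(=O)[C@H]([C@@H]13)[C@@H]2c1ccc2OC(c3ccccc3)(c3ccccc3)Oc2c1)O[C@H](Cc1ccc2OC(c3ccccc3)(c3ccccc3)Oc2c1)C(=O)OC(C)(C)C
F3 | step 9 | protected diketo acid: 17 with both catechols as diphenylmethylene ketals and the lactate carboxyl as tert-butyl ester | O=C(/C=C/C1=C[C@H]2C(=O)C(=O)[C@@H]1[C@H](C(=O)O)[C@H]2c1ccc2OC(c3ccccc3)(c3ccccc3)Oc2c1)O[C@H](Cc1ccc2OC(c3ccccc3)(c3ccccc3)Oc2c1)C(=O)OC(C)(C)C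
F4 | step 6 | tert-butyl (2S)-3-(2,2-diphenyl-1,3-benzodioxol-5-yl)-2-{[(trifluoromethyl)sulfonyl]oxy}propanoate | CC(C)(C)OC(=O)[C@@H](OS(=O)(=O)C(F)(F)F)Cc1ccc2OC(c3ccccc3)(c3ccccc3)Oc2c1
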